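**Plan**
- Retrosynthesis: the side chain is saturated last (a C7≡C8 alkyne is the helper). The lactone is cut at C1–O, and the lactone oxygen on C4 is exchanged for a formyl group (Baeyer–Villiger retron). O–C6 and C3–C4 of the 1,2-dioxane are cut together, and C4 and C6 are re-joined as a cyclopropane. Finally C5 is cut (methylene transfer) and C6–C7 is cut (sp2–sp coupling).
- Enabling feature: in the dioxane ring the two fully substituted carbons C4 and C6 are separated only by the C5 methylene, so they are the two ends of a cyclopropane C–C bond. The other ring atoms, O–O–C3, form a three-atom unit that is nucleophilic at oxygen and electrophilic at carbon (peroxycarbenium ion). Together this is the retron of a (3+3) annulation.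
- Forward order: enyne ester, cyclopropane (temporary ring), 1,2-dioxane (step 7), γ-lactone (step 8), saturated chain (step 9).
- Helpers: CHO on C4 is the acceptor and is replaced by O with retention. Alkynyl on C6 is the donor and the slim axial group and is hydrogenated. Et3Si on the peroxide is lost in step 7.
- Stereochemistry: alkene geometry (step 1) plus reagent-controlled cyclopropanation (step 4) set C6, which is transferred with inversion. C4 and C3 follow from the chair closure in step 7, and the cis ring fusion is secured again in step 8.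

Key step: step 7

Remark: polyketide numbering of the target is used for all intermediates (C1 lactone C=O, C2 CH2, C3 CH–OO, C4 C(CH3)–O, C5 CH2, C6 C(CH3)–OO, C7 onward side chain); in it the target is (3S,4S,6R).

Step 1
Reactants: 1 ethyl 2-methyl-3-oxobutanoate
Product: 2 ethyl (Z)-2-methyl-3-(trifluoromethylsulfonyloxy)but-2-enoate
Conditions: Tf2O, sat. aq LiOH, toluene, 5 °C
Reagents that add atoms: trifluoromethanesulfonic anhydride, O=S(=O)(OS(=O)(=O)C(F)(F)F)C(F)(F)F
Why: Enol triflate formation by O-sulfonylation of the lithium-chelated Z-enolate should place OTf cis to the ester and so fix the alkene geometry that later decides the configuration of the cyclopropane.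

Step 2
Reactants: 2 ethyl (Z)-2-methyl-3-(trifluoromethylsulfonyloxy)but-2-enoate; 3 hexadec-1-yne
Product: 4 ethyl (Z)-2,3-dimethylnonadec-2-en-4-ynoate
Conditions: PdCl2(PPh3)2 (3 mol %), CuI (5 mol %), Et3N, THF, rt
Reagents that add atoms: none
Why: Sonogashira coupling of an electron-poor alkenyl triflate proceeds with retention of alkene geometry and brings in the whole side chain as an alkynyl group cis to the ester.

Step 3
Reactants: 4 ethyl (Z)-2,3-dimethylnonadec-2-en-4-ynoate
Product: 5 (Z)-2,3-dimethylnonadec-2-en-4-yn-1-ol
Conditions: i-Bu2AlH (2.5 equiv), CH2Cl2, −78 to 0 °C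
Reagents that add atoms: none
Why: 1,2-Reduction of an α,β-unsaturated ester by a dialkylaluminium hydride gives the allylic alcohol without touching the enyne or its geometry.

Step 4
Reactants: 5 (Z)-2,3-dimethylnonadec-2-en-4-yn-1-ol
Product: 6 [(1R,2R)-2-(hexadec-1-yn-1-yl)-1,2-dimethylcyclopropyl]methanol
Conditions: Et2Zn, CH2I2, DME, CH2Cl2, −10 °C, giving Zn(CH2I)2·DME; then 5 and (4S,5S)-2-butyl-N,N,N',N'-tetramethyl-1,3,2-dioxaborolane-4,5-dicarboxamide (1.2 equiv), −10 °C to rt
Reagents that add atoms: diiodomethane, ICI
Why: In the Charette asymmetric Simmons–Smith cyclopropanation the zinc alkoxide bound to the chiral dioxaborolane delivers CH2 (the future C5) stereospecifically to one alkene face, which sets C6 (and, for the time being, C4), the (S,S) controller being chosen by the established facial model.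

Step 5
Reactants: 6 [(1R,2R)-2-(hexadec-1-yn-1-yl)-1,2-dimethylcyclopropyl]methanol
Product: 7 (1R,2R)-2-(hexadec-1-yn-1-yl)-1,2-dimethylcyclopropane-1-carbaldehyde
Conditions: Dess–Martin periodinane, CH2Cl2, 0 °C to rt
Reagents that add atoms: none
Why: Dess–Martin oxidation turns the primary alcohol into the formyl acceptor under near-neutral conditions that should leave the donor–acceptor cyclopropane, its two stereocentres and the alkyne intact.

Step 6
Reactants: 8 dimethyl (E)-hex-3-enedioate
Product: 10 methyl 3-methoxy-3-[(triethylsilyl)peroxy]propanoate (racemic), via methoxy hydroperoxide 9 (not isolated)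
Conditions: O3, CH2Cl2–MeOH, −78 °C; N2 purge, cold evaporation; then Et3SiCl, imidazole, CH2Cl2, 0 °C
Reagents that add atoms: ozone, [O-][O+]=O; methanol, CO; chlorotriethylsilane, CC[Si](Cl)(CC)CC
Why: Ozonolysis in methanol (Criegee mechanism) traps the carbonyl oxide as the α-methoxy hydroperoxide, the symmetric alkene removing any regiochemical question, and O-silylation masks the OOH group, while the racemic acetal centre is erased in step 7.

Step 7
Reactants: 7 (1R,2R)-2-(hexadec-1-yn-1-yl)-1,2-dimethylcyclopropane-1-carbaldehyde; 10 methyl 3-methoxy-3-[(triethylsilyl)peroxy]propanoate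
Product: 12 methyl 2-[(3S,4S,6S)-4-formyl-6-(hexadec-1-yn-1-yl)-4,6-dimethyl-1,2-dioxan-3-yl]acetate, via ring-opened silyl enol ether 11 (not isolated)
Conditions: Et3SiOTf (0.2 equiv), 2,6-di-tert-butyl-4-methylpyridine (0.05 equiv), 4 Å MS, CH2Cl2, −78 to −30 °C
Reagents that add atoms: none
Why: Proposed new method: Et3SiOTf silylates the formyl oxygen of 7, the outer peroxide oxygen of 10 opens the activated ring at the donor carbon C6 from the side opposite C4 (new O–C6 bond, C4–C6 bond broken) and hands its silyl group on to give silyl enol ether 11, after which the regenerated silyl triflate ionises the OMe group and enol carbon C4 adds to the peroxycarbenium carbon C3 (new C3–C4 bond) with release of Et3SiOMe and of the catalyst. The closest known reaction types are the Lewis-acid (3+3) annulation of donor–acceptor cyclopropanes with nitrones, the Lewis-acid ring opening of such cyclopropanes by hydroperoxides and the addition of silyl enol ethers to peroxycarbenium ions, and what is new is their union on a mono-formyl cyclopropane whose two reacting carbons are both fully substituted. One ring is closed, the 1,2-dioxane, in a 6-(enolexo)-endo-trig mode in which C3 and its oxygen lie inside and the enol C=C outside the new ring. C6 is controlled by inversion of the centre set in step 4, whereas C4 and C3 are controlled by a chair transition state that keeps both methyl groups and the CH2CO2Me arm equatorial and leaves the 1,3-diaxial sites to the two slimmest groups, the linear alkynyl on C6 and the sp2 enol carbon on C4, which is the relative configuration of the target. The step needs attack at C6 and not at C5 or at the carbonyl carbon, opening without a free propargylic cation, and C–C closure before loss of a C2 proton from the peroxycarbenium ion. The alkynyl and methyl donors polarise only the C4–C6 bond, carbonyl addition of the peroxide is reversible and unproductive, the non-nucleophilic counterion and the low temperature should hold a tight ion pair, and the six-membered closure is intramolecular, while a β-peroxyacrylate formed by proton loss would still be an acceptor for the same enol carbon at C3.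

Step 8
Reactants: 12 methyl 2-[(3S,4S,6S)-4-formyl-6-(hexadec-1-yn-1-yl)-4,6-dimethyl-1,2-dioxan-3-yl]acetate
Product: 14 (3S,4S,6S)-3,6-epidioxy-4-hydroxy-4,6-dimethyldocos-7-ynoic acid 1,4-lactone, via tertiary formate 13 (not isolated)
Conditions: m-CPBA, CH2Cl2, 0 °C to rt; then K2CO3, MeOH, 0 °C
Reagents that add atoms: 3-chloroperbenzoic acid, OOC(=O)c1cccc(Cl)c1
Why: In the Baeyer–Villiger oxidation of the α-quaternary aldehyde the fully substituted C4 should migrate to oxygen with retention, and methanolysis of the labile formate frees the tertiary alkoxide, which closes the γ-lactone (5-exo-trig) on the cis CH2CO2Me arm, any C3 epimer being funnelled to the cis-fused bicycle by reversible retro-oxa-Michael and oxa-Michael addition.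

Step 9
Reactants: 14 (3S,4S,6S)-3,6-epidioxy-4-hydroxy-4,6-dimethyldocos-7-ynoic acid 1,4-lactone
Product: 15 (3S,4S,6R)-3,6-epidioxy-4-hydroxy-4,6-dimethyldocosanoic acid 1,4-lactone (target)
Conditions: KO2CN=NCO2K (excess, in portions), AcOH, MeOH–CH2Cl2, 0 °C to rt
Reagents that add atoms: none
Why: Diimide reduction transfers H2 in a concerted way first to C≡C and then to C=C and is the classical means of saturating C–C multiple bonds beside an O–O bond, which it should leave intact together with the lactone and the three stereocentres (the C6 descriptor changes from S to R only through the change in substituent ranking).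

**Compound list**
1 | ethyl 2-methyl-3-oxobutanoate (racemic) | CCOC(=O)C(C)C(C)=O | starting material
2 | ethyl (Z)-2-methyl-3-(trifluoromethylsulfonyloxy)but-2-enoate | CCOC(=O)/C(C)=C(OS(=O)(=O)C(F)(F)F)/C | intermediate
3 | hexadec-1-yne | C#CCCCCCCCCCCCCCC | starting material
4 | ethyl (Z)-2,3-dimethylnonadec-2-en-4-ynoate | CCOC(=O)/C(C)=C(C#CCCCCCCCCCCCCCC)/C | intermediate
5 | (Z)-2,3-dimethylnonadec-2-en-4-yn-1-ol | OC/C(C)=C(C#CCCCCCCCCCCCCCC)/C | intermediate
6 | [(1R,2R)-2-(hexadec-1-yn-1-yl)-1,2-dimethylcyclopropyl]methanol (CH2OH and alkynyl cis) | CCCCCCCCCCCCCCC#C[C@@]1(C)C[C@@]1(C)CO | intermediate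
7 | (1R,2R)-2-(hexadec-1-yn-1-yl)-1,2-dimethylcyclopropane-1-carbaldehyde | CCCCCCCCCCCCCCC#C[C@@]1(C)C[C@@]1(C)C=O | intermediate
8 | dimethyl (E)-hex-3-enedioate | COC(=O)C/C=C/CC(=O)OC | starting material
9 | methyl 3-hydroperoxy-3-methoxypropanoate (racemic) | COC(CC(=O)OC)OO | intermediate
10 | methyl 3-methoxy-3-[(triethylsilyl)peroxy]propanoate (racemic) | COC(CC(=O)OC)OO[Si](CC)(CC)CC | intermediate
11 | methyl 3-methoxy-3-({(4S)-2,4-dimethyl-1-[(triethylsilyl)oxy]icos-1-en-5-yn-4-yl}peroxy)propanoate (enol geometry and acetal centre undefined) | CCCCCCCCCCCCCCC#C[C@](C)(CC(C)=CO[Si](CC)(CC)CC)OOC(CC(=O)OC)OC | intermediate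
12 | methyl 2-[(3S,4S,6S)-4-formyl-6-(hexadec-1-yn-1-yl)-4,6-dimethyl-1,2-dioxan-3-yl]acetate | CCCCCCCCCCCCCCC#C[C@]1(C)C[C@](C)(C=O)[C@H](CC(=O)OC)OO1 | intermediate
13 | methyl 2-[(3S,4S,6S)-4-(formyloxy)-6-(hexadec-1-yn-1-yl)-4,6-dimethyl-1,2-dioxan-3-yl]acetate | CCCCCCCCCCCCCCC#C[C@]1(C)C[C@](C)(OC=O)[C@H](CC(=O)OC)OO1 | intermediate
14 | (3S,4S,6S)-3,6-epidioxy-4-hydroxy-4,6-dimethyldocos-7-ynoic acid 1,4-lactone | CCCCCCCCCCCCCCC#C[C@]1(C)C[C@]2(C)OC(=O)C[C@@H]2OO1 | intermediate
15 | (3S,4S,6R)-3,6-epidioxy-4-hydroxy-4,6-dimethyldocosanoic acid 1,4-lactone | CCCCCCCCCCCCCCCC[C@]1(C)C[C@]2(C)OC(=O)C[C@@H]2OO1 | target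

Total step count: 9. Longest linear sequence: 8 (steps 1–5 and 7–9).

**Steps most likely to fail**

**Step 7 (bears the label).**
- What may go wrong: the ring ionises to a free cation before the peroxide arrives, which erodes the C6 information. The formylcyclopropane may rearrange to a dihydrofuran. The peroxyacetal may fragment heterolytically under the Lewis acid.
- Fallback, from 7 back to 12, built only from known reaction types: step 6 is stopped before silylation and hydroperoxide 9 is isolated. It opens 7 under Sc(OTf)3 catalysis in CH2Cl2 (Lewis-acid ring opening of a donor–acceptor cyclopropane by a hydroperoxide) to give the γ-peroxy aldehyde F1. Et3SiOTf and Et3N convert this into silyl enol ether 11, which is now purified. SnCl4 at −78 °C then ionises the peroxyacetal and closes the ring (addition of a silyl enol ether to a peroxycarbenium ion). Each of the two bonds is thus made and checked on its own.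

**Step 8.**
- What may go wrong: hydride migrates instead of C4 in the peracid adduct, or the hindered aldehyde is oxidised so slowly that the alkyne is attacked.
- Fallback, from 12 back to 14, which replaces the aldehyde migration by a carboxy-inversion sequence: Pinnick oxidation (NaClO2, NaH2PO4, 2-methylbut-2-ene, t-BuOH–H2O) gives the dioxane-4-carboxylic acid F2, which is also what hydride migration would deliver. DCC and m-CPBA convert it into the mixed diacyl peroxide F3. Gentle warming in MeCN brings about the carboxy inversion with retention at C4 to give the mixed carbonic anhydride F4. K2CO3 in MeOH then cleaves this and lets the freed alkoxide lactonise to 14.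

**Step 9.**
- What may go wrong: the reduction stalls at the alkene next to the quaternary centre, and long exposure to the acidic methanolic medium follows.
- Fallback, from 14 back to 15, which splits the saturation into two different events: diimide is used only for the fast first half, giving the (Z)-alkene F5. The alkene is then hydrogenated with H2 (1 atm) and RhCl(PPh3)3 in benzene, a homogeneous catalyst type that has been used on alkenes in the presence of dialkyl peroxides.

Further compounds
F1 | step 7 | methyl 3-{[(4S)-2,4-dimethyl-1-oxoicos-5-yn-4-yl]peroxy}-3-methoxypropanoate (C2 and acetal centre undefined) | CCCCCCCCCCCCCCC#C[C@](C)(CC(C)C=O)OOC(CC(=O)OC)OC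
F2 | step 8 | (3S,4S,6S)-6-(hexadec-1-yn-1-yl)-3-(2-methoxy-2-oxoethyl)-4,6-dimethyl-1,2-dioxane-4-carboxylic acid | CCCCCCCCCCCCCCC#C[C@]1(C)C[C@](C)(C(=O)O)[C@H](CC(=O)OC)OO1
F3 | step 8 | 3-chlorobenzoyl (3S,4S,6S)-6-(hexadec-1-yn-1-yl)-3-(2-methoxy-2-oxoethyl)-4,6-dimethyl-1,2-dioxane-4-carbonyl peroxide | CCCCCCCCCCCCCCC#C[C@]1(C)C[C@](C)(C(=O)OOC(=O)c2cccc(Cl)c2)[C@H](CC(=O)OC)OO1
F4 | step 8 | 3-chlorobenzoic (3S,4S,6S)-6-(hexadec-1-yn-1-yl)-3-(2-methoxy-2-oxoethyl)-4,6-dimethyl-1,2-dioxan-4-yl carbonic anhydride | CCCCCCCCCCCCCCC#C[C@]1(C)C[C@](C)(OC(=O)OC(=O)c2cccc(Cl)c2)[C@H](CC(=O)OC)OO1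
F5 | step 9 | (3S,4S,6S,7Z)-3,6-epidioxy-4-hydroxy-4,6-dimethyldocos-7-enoic acid 1,4-lactone | CCCCCCCCCCCCCC/C=C\[C@]1(C)C[C@]2(C)OC(=O)C[C@@H]2OO1
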